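**Retrosynthetic overview**

1. The C10 iodide, the C9 ketone and the C7 acetate are late functional-group operations on a 9-silyloxy-7,12-diol ester; C1–C5 and the 5Z alkene come from a Wittig reaction on a C6 lactol.
2. Feature used: on the five-membered ring C8–C12 the tertiary C12 hydroxyl and the C7-bearing branch on C8 are cis, so O12 and C6 can be tied as a temporary cis-fused γ-lactone (ring O12–C12–C8–C7–C6), whose convex face then sets the C7 oxygen.
3. Key disconnection: C12–C13, by 1,2-addition of a 3-boryl-octa-1,2-diene through its CH2 terminus to the C12 ketone of a trans-5-(methoxycarbonylmethyl)-4-silyloxycyclopent-2-enone, anti to the C8 arm, followed by closure of O12 onto the C6 ester.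
4. Ring order: the carbocycle is bought as (S)-4-silyloxycyclopent-2-enone (its carbonyl becomes C12, its carbinol the future C9 ketone, its CH2 becomes C8); the lactone ring is formed in step 4 and opened again in step 9.

Key step: step 4

Remark: prostanoid numbering (C1 = ester carbon, ring = C8–C12, C13–C20 = lower chain) is used for every intermediate, and boronic acid 7 is assumed to be usable as a titrated toluene solution under argon without isolation in pure form.

**Route**

Step 1
Reactants: 1 (S)-4-(tert-butyldimethylsilyloxy)cyclopent-2-en-1-one; 2 methyl bromoacetate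
Product: 4 methyl 2-[(1S,5R)-5-(tert-butyldimethylsilyloxy)-2-oxocyclopent-3-en-1-yl]acetate (arm trans to the silyloxy group), via lithium dienolate 3 (not isolated)
Conditions: LiN(i-Pr)2, THF, −78 °C; then 2, DMPU, −78 to −40 °C
Reagents that add atoms: none
Why: Kinetic α′-deprotonation gives the cross-conjugated lithium dienolate, and enolate alkylation with the activated primary bromide should occur on the face away from the adjacent C9 silyloxy group, which sets C8 trans to C9, while loss of silyloxide is held back because it would give a cyclopentadienone.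

Step 2
Reactants: 5 oct-2-yn-1-ol
Product: 6 methyl oct-2-yn-1-yl carbonate
Conditions: ClCO2Me, pyridine, CH2Cl2, 0 °C
Reagents that add atoms: methyl chloroformate, COC(=O)Cl
Why: O-Acylation of the primary alcohol with a chloroformate (carbonate formation) installs the propargylic leaving group needed for the SN2′ borylation.

Step 3
Reactants: 6 methyl oct-2-yn-1-yl carbonate
Product: 7 (octa-1,2-dien-3-yl)boronic acid
Conditions: B2(OH)4, mesitylcopper Cu(C6H2Me3) (cat.), P(OMe)3 (cat.), MeOH, 3 Å MS, −10 °C; degassed dilute HCl/toluene extraction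
Reagents that add atoms: tetrahydroxydiboron, OB(O)B(O)O
Why: Copper-catalysed γ-selective borylation of a propargylic carbonate (borylcupration of the alkyne with boron on the pentyl-bearing carbon, the future C15, then β-elimination of the carbonate, overall SN2′) should give the 1,1-disubstituted allenylboron compound and no propargyl isomer.

Step 4
Reactants: 4 methyl 2-[(1S,5R)-5-(tert-butyldimethylsilyloxy)-2-oxocyclopent-3-en-1-yl]acetate; 7 (octa-1,2-dien-3-yl)boronic acid
Product: 10 (3aS,4R,6aR)-4-(tert-butyldimethylsilyloxy)-6a-(oct-2-yn-1-yl)-3,3a,4,6a-tetrahydro-2H-cyclopenta[b]furan-2-one (cis-fused O12–C6 lactone), via borate ester 8 (not isolated), via hydroxy ester 9 (not isolated)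
Conditions: 7 (2 equiv), 3 Å MS, toluene, 0 °C to rt; pH 7 buffer work-up; then DBU (0.2 equiv), toluene, 50 °C
Reagents that add atoms: none
Why: The boronic acid binds the C12 carbonyl oxygen and the allene CH2 terminus bonds to C12 in a closed six-membered transition state (propargylboration with allylic transposition, SE2′), so the boron-bearing carbon becomes the alkyne carbon C15 and only the oct-2-ynyl constitution can arise; the closest known reaction type is the additive-free propargylboration of ketones with allenylboronic acids. The free boronic acid is chosen because it reaches ketones without a zinc or copper co-catalyst, whose boron-to-metal exchange would open a propargyl/allenyl metal equilibrium and with it the isomeric allenyl carbinol. After hydrolysis of borate 8, the lactone ring is closed by 5-exo-trig acyl substitution of the tertiary C12 hydroxyl of 9 on the C6 methyl ester under DBU, which only the isomer with O12 cis to the C8 arm can do. The new stereocentre C12 is controlled by the substrate: the reagent should approach the carbonyl face anti to the adjacent C8 CH2CO2Me group, as nucleophiles do with 2,3-trans-disubstituted cyclopentanones, so C13 ends trans and O12 cis to that arm. The step needs 1,2- and not 1,4-addition, which the oxygen-bound cyclic transition state secures, and it needs this facial selectivity although the C9 silyloxy group lies on the attack face, which the closer C8 substituent should secure; any trans hydroxy ester cannot lactonise and separates as a much more polar compound.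

Step 5
Reactants: 10 (3aS,4R,6aR)-4-(tert-butyldimethylsilyloxy)-6a-(oct-2-yn-1-yl)-3,3a,4,6a-tetrahydro-2H-cyclopenta[b]furan-2-one
Product: 12 (3R,3aS,4R,6aR)-4-(tert-butyldimethylsilyloxy)-3-hydroxy-6a-(oct-2-yn-1-yl)-3,3a,4,6a-tetrahydro-2H-cyclopenta[b]furan-2-one (C7 hydroxyl on the convex face and cis to H-8), via potassium enolate 11 (not isolated)
Conditions: KN(SiMe3)2, THF, −78 °C; then 3-phenyl-2-(phenylsulfonyl)oxaziridine, −78 °C; AcOH quench
Reagents that add atoms: 3-phenyl-2-(phenylsulfonyl)oxaziridine, O=S(=O)(N1OC1c1ccccc1)c1ccccc1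
Why: Oxygen transfer from the N-sulfonyloxaziridine to the potassium lactone enolate (Davis hydroxylation) should occur on the convex face of the cis-fused bicycle, syn to H-8 and away from the cyclopentene ring, which sets the C7 carbinol with the configuration of the target.

Step 6
Reactants: 12 (3R,3aS,4R,6aR)-4-(tert-butyldimethylsilyloxy)-3-hydroxy-6a-(oct-2-yn-1-yl)-3,3a,4,6a-tetrahydro-2H-cyclopenta[b]furan-2-one
Product: 13 (3R,3aS,4R,6aR)-4-(tert-butyldimethylsilyloxy)-3-hydroxy-6a-[(2Z)-oct-2-en-1-yl]-3,3a,4,6a-tetrahydro-2H-cyclopenta[b]furan-2-one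
Conditions: H2 (1 atm), Pd on CaCO3 poisoned with Pb(OAc)2 (Lindlar catalyst), quinoline, EtOAc, rt
Reagents that add atoms: none
Why: Lindlar semi-hydrogenation (syn delivery of hydrogen on the poisoned palladium surface) converts the C14–C15 alkyne into the Z alkene and leaves the hindered ring alkene untouched.

Step 7
Reactants: 13 (3R,3aS,4R,6aR)-4-(tert-butyldimethylsilyloxy)-3-hydroxy-6a-[(2Z)-oct-2-en-1-yl]-3,3a,4,6a-tetrahydro-2H-cyclopenta[b]furan-2-one
Product: 14 (3R,3aS,4R,6aR)-4-(tert-butyldimethylsilyloxy)-3-(2-methoxypropan-2-yloxy)-6a-[(2Z)-oct-2-en-1-yl]-3,3a,4,6a-tetrahydro-2H-cyclopenta[b]furan-2-one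
Conditions: 2-methoxypropene, PPTS (cat.), CH2Cl2, 0 °C; Et3N quench
Reagents that add atoms: 2-methoxypropene, COC(C)=C
Why: Acid-catalysed addition of the C7 hydroxyl to the enol ether (mixed-acetal protection) masks it as a base-stable group that cannot migrate, so that no free alkoxide sits next to the C9 silyl ether or the aldehyde during the olefination.

Step 8
Reactants: 14 (3R,3aS,4R,6aR)-4-(tert-butyldimethylsilyloxy)-3-(2-methoxypropan-2-yloxy)-6a-[(2Z)-oct-2-en-1-yl]-3,3a,4,6a-tetrahydro-2H-cyclopenta[b]furan-2-one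
Product: 15 (3R,3aS,4R,6aR)-4-(tert-butyldimethylsilyloxy)-3-(2-methoxypropan-2-yloxy)-6a-[(2Z)-oct-2-en-1-yl]-3,3a,4,6a-tetrahydro-2H-cyclopenta[b]furan-2-ol (lactol as a mixture of C6 anomers)
Conditions: i-Bu2AlH, CH2Cl2, −78 °C; aq. KNaC4H4O6 (potassium sodium tartrate)
Reagents that add atoms: none
Why: Partial reduction of a γ-lactone with the aluminium hydride at −78 °C stops at the tetrahedral aluminium hemiacetal, which gives the lactol on work-up.

Step 9
Reactants: 15 (3R,3aS,4R,6aR)-4-(tert-butyldimethylsilyloxy)-3-(2-methoxypropan-2-yloxy)-6a-[(2Z)-oct-2-en-1-yl]-3,3a,4,6a-tetrahydro-2H-cyclopenta[b]furan-2-ol; 16 (4-carboxybutyl)triphenylphosphonium bromide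
Product: 18 (5Z,7S,8S,9R,12R,14Z)-9-(tert-butyldimethylsilyloxy)-12-hydroxy-7-(2-methoxypropan-2-yloxy)prosta-5,10,14-trien-1-oic acid, via phosphorus ylide 17 (not isolated)
Conditions: 16, KOt-Bu, THF, 0 °C to rt; then 15, 0 °C to rt; cold aq. NaH2PO4 (pH 5) work-up
Reagents that add atoms: none
Why: Wittig olefination of the lactol through its open hydroxy-aldehyde form with the non-stabilised, lithium-free ylide should give the 5Z alkene under kinetic control and frees the C12 tertiary hydroxyl, while C7, which carries an acetal oxygen, should not epimerise.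

Step 10
Reactants: 18 (5Z,7S,8S,9R,12R,14Z)-9-(tert-butyldimethylsilyloxy)-12-hydroxy-7-(2-methoxypropan-2-yloxy)prosta-5,10,14-trien-1-oic acid
Product: 20 methyl (5Z,7S,8S,9R,12R,14Z)-9-(tert-butyldimethylsilyloxy)-7,12-dihydroxyprosta-5,10,14-trien-1-oate, via acetal ester 19 (not isolated)
Conditions: Me3SiCHN2, toluene/MeOH, 0 °C; then PPTS (cat.), MeOH, rt
Reagents that add atoms: (trimethylsilyl)diazomethane, C[Si](C)(C)C=[N+]=[N-]
Why: Methylation of the carboxylic acid by the diazoalkane (esterification) and then acid-catalysed methanolysis of the mixed acetal (transacetalisation) free the C7 hydroxyl under conditions that leave the secondary silyl ether and the tertiary allylic alcohol alone; material that lost the acetal during the work-up of step 9 converges here.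

Step 11
Reactants: 20 methyl (5Z,7S,8S,9R,12R,14Z)-9-(tert-butyldimethylsilyloxy)-7,12-dihydroxyprosta-5,10,14-trien-1-oate
Product: 21 methyl (5Z,7S,8S,9R,12R,14Z)-7-acetoxy-9-(tert-butyldimethylsilyloxy)-12-hydroxyprosta-5,10,14-trien-1-oate
Conditions: Ac2O, pyridine, DMAP (cat.), CH2Cl2, 0 °C
Reagents that add atoms: acetic anhydride, CC(=O)OC(C)=O
Why: Nucleophile-catalysed acylation takes the secondary allylic C7 hydroxyl and not the hindered tertiary C12 hydroxyl.

Step 12
Reactants: 21 methyl (5Z,7S,8S,9R,12R,14Z)-7-acetoxy-9-(tert-butyldimethylsilyloxy)-12-hydroxyprosta-5,10,14-trien-1-oate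
Product: 22 methyl (5Z,7S,8R,9R,12R,14Z)-7-acetoxy-9,12-dihydroxyprosta-5,10,14-trien-1-oate
Conditions: HF·pyridine, pyridine, THF, 0 °C to rt
Reagents that add atoms: none
Why: Fluoride-mediated desilylation under buffered acidic conditions cleaves the Si–O bond without the acetate migration or hydrolysis that a basic fluoride source could cause.

Step 13
Reactants: 22 methyl (5Z,7S,8R,9R,12R,14Z)-7-acetoxy-9,12-dihydroxyprosta-5,10,14-trien-1-oate
Product: 23 methyl (5Z,7S,8R,12R,14Z)-7-acetoxy-12-hydroxy-9-oxoprosta-5,10,14-trien-1-oate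
Conditions: Dess–Martin periodinane, CH2Cl2, 0 °C to rt
Reagents that add atoms: none
Why: Dess–Martin oxidation converts the secondary allylic C9 alcohol into the enone, cannot touch the tertiary C12 alcohol, and runs without base, so the β-acetoxy ketone is not pushed to eliminate.

Step 14
Reactants: 23 methyl (5Z,7S,8R,12R,14Z)-7-acetoxy-12-hydroxy-9-oxoprosta-5,10,14-trien-1-oate
Product: 24 methyl (5Z,7S,8R,12S,14Z)-7-acetoxy-12-hydroxy-10-iodo-9-oxoprosta-5,10,14-trien-1-oate (7-acetoxy-7,8-dihydroiodovulone I)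
Conditions: I2, pyridine, CH2Cl2, 0 °C to rt, dark
Reagents that add atoms: iodine, II
Why: Amine-mediated α-iodination of the enone (conjugate addition of pyridine at C11, iodination of the enolate at C10, loss of pyridine; an addition–elimination of the Baylis–Hillman type) places iodine on C10, the only α-vinylic position.

**Compound list**

1 | (S)-4-(tert-butyldimethylsilyloxy)cyclopent-2-en-1-one | O=C1C=C[C@@H](O[Si](C)(C)C(C)(C)C)C1 | starting material
2 | methyl bromoacetate | COC(=O)CBr | starting material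
3 | lithium (R)-3-(tert-butyldimethylsilyloxy)cyclopenta-1,4-dien-1-olate (cross-conjugated dienolate of 1) | [Li+].[O-]C1=C[C@H](O[Si](C)(C)C(C)(C)C)C=C1 | intermediate
4 | methyl 2-[(1S,5R)-5-(tert-butyldimethylsilyloxy)-2-oxocyclopent-3-en-1-yl]acetate | O=C1C=C[C@@H](O[Si](C)(C)C(C)(C)C)[C@@H]1CC(=O)OC | intermediate
5 | oct-2-yn-1-ol | CCCCCC#CCO | starting material
6 | methyl oct-2-yn-1-yl carbonate | CCCCCC#CCOC(=O)OC | intermediate
7 | (octa-1,2-dien-3-yl)boronic acid | C=C=C(CCCCC)B(O)O | intermediate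
8 | methyl 2-[(1S,2R,5R)-5-(tert-butyldimethylsilyloxy)-2-(dihydroxyboryloxy)-2-(oct-2-yn-1-yl)cyclopent-3-en-1-yl]acetate (O12 borate) | CCCCCC#CC[C@@]1(OB(O)O)C=C[C@@H](O[Si](C)(C)C(C)(C)C)[C@@H]1CC(=O)OC | intermediate
9 | methyl 2-[(1S,2R,5R)-5-(tert-butyldimethylsilyloxy)-2-hydroxy-2-(oct-2-yn-1-yl)cyclopent-3-en-1-yl]acetate (hydroxyl cis to the acetate arm) | CCCCCC#CC[C@@]1(O)C=C[C@@H](O[Si](C)(C)C(C)(C)C)[C@@H]1CC(=O)OC | intermediate
10 | (3aS,4R,6aR)-4-(tert-butyldimethylsilyloxy)-6a-(oct-2-yn-1-yl)-3,3a,4,6a-tetrahydro-2H-cyclopenta[b]furan-2-one | CCCCCC#CC[C@@]12C=C[C@@H](O[Si](C)(C)C(C)(C)C)[C@@H]1CC(=O)O2 | intermediate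
11 | potassium enolate of lactone 10 (C6–C7 enolate) | [K+].CCCCCC#CC[C@@]12C=C[C@@H](O[Si](C)(C)C(C)(C)C)[C@@H]1C=C([O-])O2 | intermediate
12 | (3R,3aS,4R,6aR)-4-(tert-butyldimethylsilyloxy)-3-hydroxy-6a-(oct-2-yn-1-yl)-3,3a,4,6a-tetrahydro-2H-cyclopenta[b]furan-2-one | CCCCCC#CC[C@@]12C=C[C@@H](O[Si](C)(C)C(C)(C)C)[C@@H]1[C@@H](O)C(=O)O2 | intermediate
13 | (3R,3aS,4R,6aR)-4-(tert-butyldimethylsilyloxy)-3-hydroxy-6a-[(2Z)-oct-2-en-1-yl]-3,3a,4,6a-tetrahydro-2H-cyclopenta[b]furan-2-one | CCCCC/C=C\C[C@@]12C=C[C@@H](O[Si](C)(C)C(C)(C)C)[C@@H]1[C@@H](O)C(=O)O2 | intermediate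
14 | (3R,3aS,4R,6aR)-4-(tert-butyldimethylsilyloxy)-3-(2-methoxypropan-2-yloxy)-6a-[(2Z)-oct-2-en-1-yl]-3,3a,4,6a-tetrahydro-2H-cyclopenta[b]furan-2-one | CCCCC/C=C\C[C@@]12C=C[C@@H](O[Si](C)(C)C(C)(C)C)[C@@H]1[C@@H](OC(C)(C)OC)C(=O)O2 | intermediate
15 | (3R,3aS,4R,6aR)-4-(tert-butyldimethylsilyloxy)-3-(2-methoxypropan-2-yloxy)-6a-[(2Z)-oct-2-en-1-yl]-3,3a,4,6a-tetrahydro-2H-cyclopenta[b]furan-2-ol (anomeric mixture) | CCCCC/C=C\C[C@@]12C=C[C@@H](O[Si](C)(C)C(C)(C)C)[C@@H]1[C@@H](OC(C)(C)OC)C(O)O2 | intermediate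
16 | (4-carboxybutyl)triphenylphosphonium bromide | [Br-].OC(=O)CCCC[P+](c1ccccc1)(c1ccccc1)c1ccccc1 | starting material
17 | potassium 5-(triphenyl-λ5-phosphanylidene)pentanoate (ylide) | [K+].[O-]C(=O)CCCC=P(c1ccccc1)(c1ccccc1)c1ccccc1 | intermediate
18 | (5Z,7S,8S,9R,12R,14Z)-9-(tert-butyldimethylsilyloxy)-12-hydroxy-7-(2-methoxypropan-2-yloxy)prosta-5,10,14-trien-1-oic acid | CCCCC/C=C\C[C@@]1(O)C=C[C@@H](O[Si](C)(C)C(C)(C)C)[C@@H]1[C@H](/C=C\CCCC(=O)O)OC(C)(C)OC | intermediate
19 | methyl (5Z,7S,8S,9R,12R,14Z)-9-(tert-butyldimethylsilyloxy)-12-hydroxy-7-(2-methoxypropan-2-yloxy)prosta-5,10,14-trien-1-oate | CCCCC/C=C\C[C@@]1(O)C=C[C@@H](O[Si](C)(C)C(C)(C)C)[C@@H]1[C@H](/C=C\CCCC(=O)OC)OC(C)(C)OC | intermediate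
20 | methyl (5Z,7S,8S,9R,12R,14Z)-9-(tert-butyldimethylsilyloxy)-7,12-dihydroxyprosta-5,10,14-trien-1-oate | CCCCC/C=C\C[C@@]1(O)C=C[C@@H](O[Si](C)(C)C(C)(C)C)[C@@H]1[C@H](/C=C\CCCC(=O)OC)O | intermediate
21 | methyl (5Z,7S,8S,9R,12R,14Z)-7-acetoxy-9-(tert-butyldimethylsilyloxy)-12-hydroxyprosta-5,10,14-trien-1-oate | CCCCC/C=C\C[C@@]1(O)C=C[C@@H](O[Si](C)(C)C(C)(C)C)[C@@H]1[C@H](/C=C\CCCC(=O)OC)OC(C)=O | intermediate
22 | methyl (5Z,7S,8R,9R,12R,14Z)-7-acetoxy-9,12-dihydroxyprosta-5,10,14-trien-1-oate | CCCCC/C=C\C[C@@]1(O)C=C[C@@H](O)[C@@H]1[C@H](/C=C\CCCC(=O)OC)OC(C)=O | intermediate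
23 | methyl (5Z,7S,8R,12R,14Z)-7-acetoxy-12-hydroxy-9-oxoprosta-5,10,14-trien-1-oate | CCCCC/C=C\C[C@@]1(O)C=CC(=O)[C@@H]1[C@H](/C=C\CCCC(=O)OC)OC(C)=O | intermediate
24 | methyl (5Z,7S,8R,12S,14Z)-7-acetoxy-12-hydroxy-10-iodo-9-oxoprosta-5,10,14-trien-1-oate | CCCCC/C=C\C[C@@]1(O)C=C(I)C(=O)[C@@H]1[C@H](/C=C\CCCC(=O)OC)OC(C)=O | target

**Totals and risks**

Total step count: 14. Longest linear sequence: 13 steps (from 5 through steps 2, 3 and 4 to 14); the branch from 1 is 12 steps.

Steps most likely to fail: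

Step 4 (key step). The addition of the substituted allenylboron reagent to the conjugated, α-branched ketone may be slow, so that protodeboronation of the reagent or unselective background pathways compete. The fallback sets out from 4 and returns at 10; it brings in C13–C15 with the small parent reagent and completes the chain afterwards. Ketone 4 is treated with propargyl bromide and zinc dust in THF at 0 °C (Barbier propargylation). The allenylzinc bromide should add through its CH2 terminus in a cyclic transition state, again anti to the C8 arm. This gives methyl 2-[(1S,2R,5R)-5-(tert-butyldimethylsilyloxy)-2-hydroxy-2-(prop-2-yn-1-yl)cyclopent-3-en-1-yl]acetate F1 as its zinc alkoxide, which should close in the flask to the cis-fused lactone (3aS,4R,6aR)-4-(tert-butyldimethylsilyloxy)-6a-(prop-2-yn-1-yl)-3,3a,4,6a-tetrahydro-2H-cyclopenta[b]furan-2-one F2. The terminal alkyne of F2 is then coupled with 1-iodopentane in an alkyl Sonogashira reaction ([Pd(C3H5)Cl]2, 1,3-di(1-adamantyl)imidazolium chloride, CuI, Cs2CO3, DMF/Et2O, 45 °C), which forms C15–C16 and gives 10.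

Step 3. The free boronic acid may be lost by protodeboronation or oxidation during its preparation, extraction and storage. The fallback sets out from 6 and returns at 7; it carries the reagent in a protected, isolable form and unmasks it just before use. Carbonate 6 is borylated with B2pin2 (CuCl, KOt-Bu, Xantphos, THF, rt; the same copper-catalysed SN2′ borylation) to give 2-(octa-1,2-dien-3-yl)-4,4,5,5-tetramethyl-1,3,2-dioxaborolane F3, which can be chromatographed and stored. Immediately before step 4 the pinacol group is cleaved oxidatively (NaIO4, NH4OAc, acetone/water, rt) to release 7.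

Step 14. The β-acetoxy ketone may undergo base-induced E1cB loss of acetic acid across C7–C8 while it stands in pyridine and iodine. The fallback sets out from 18 and returns at 24; it reverses the order of acetylation and iodination, so that C7 carries a poor leaving group during the iodination.
- Acid 18 is esterified with Me3SiCHN2 without the acid stage, so that 19 is isolated.
- Bu4NF in THF at 0 °C removes the C9 silyl group and gives methyl (5Z,7S,8R,9R,12R,14Z)-9,12-dihydroxy-7-(2-methoxypropan-2-yloxy)prosta-5,10,14-trien-1-oate F4.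
- MnO2 in CH2Cl2, a neutral oxidant that spares the acetal, gives methyl (5Z,7S,8R,12R,14Z)-12-hydroxy-7-(2-methoxypropan-2-yloxy)-9-oxoprosta-5,10,14-trien-1-oate F5.
- I2 and pyridine in CH2Cl2 give methyl (5Z,7S,8R,12S,14Z)-12-hydroxy-10-iodo-7-(2-methoxypropan-2-yloxy)-9-oxoprosta-5,10,14-trien-1-oate F6.
- PPTS in MeOH removes the acetal and gives methyl (5Z,7S,8R,12S,14Z)-7,12-dihydroxy-10-iodo-9-oxoprosta-5,10,14-trien-1-oate F7.
- Ac2O and pyridine at 0 °C without DMAP then acetylate the secondary C7 hydroxyl selectively and give 24.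

**Further compounds**

F1 | step 4 | methyl 2-[(1S,2R,5R)-5-(tert-butyldimethylsilyloxy)-2-hydroxy-2-(prop-2-yn-1-yl)cyclopent-3-en-1-yl]acetate | C#CC[C@@]1(O)C=C[C@@H](O[Si](C)(C)C(C)(C)C)[C@@H]1CC(=O)OC
F2 | step 4 | (3aS,4R,6aR)-4-(tert-butyldimethylsilyloxy)-6a-(prop-2-yn-1-yl)-3,3a,4,6a-tetrahydro-2H-cyclopenta[b]furan-2-one | C#CC[C@@]12C=C[C@@H](O[Si](C)(C)C(C)(C)C)[C@@H]1CC(=O)O2
F3 | step 3 | 2-(octa-1,2-dien-3-yl)-4,4,5,5-tetramethyl-1,3,2-dioxaborolane | C=C=C(CCCCC)B1OC(C)(C)C(C)(C)O1
F4 | step 14 | methyl (5Z,7S,8R,9R,12R,14Z)-9,12-dihydroxy-7-(2-methoxypropan-2-yloxy)prosta-5,10,14-trien-1-oate | CCCCC/C=C\C[C@@]1(O)C=C[C@@H](O)[C@@H]1[C@H](/C=C\CCCC(=O)OC)OC(C)(C)OC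
F5 | step 14 | methyl (5Z,7S,8R,12R,14Z)-12-hydroxy-7-(2-methoxypropan-2-yloxy)-9-oxoprosta-5,10,14-trien-1-oate | CCCCC/C=C\C[C@@]1(O)C=CC(=O)[C@@H]1[C@H](/C=C\CCCC(=O)OC)OC(C)(C)OC
F6 | step 14 | methyl (5Z,7S,8R,12S,14Z)-12-hydroxy-10-iodo-7-(2-methoxypropan-2-yloxy)-9-oxoprosta-5,10,14-trien-1-oate | CCCCC/C=C\C[C@@]1(O)C=C(I)C(=O)[C@@H]1[C@H](/C=C\CCCC(=O)OC)OC(C)(C)OC
F7 | step 14 | methyl (5Z,7S,8R,12S,14Z)-7,12-dihydroxy-10-iodo-9-oxoprosta-5,10,14-trien-1-oate | CCCCC/C=C\C[C@@]1(O)C=C(I)C(=O)[C@@H]1[C@H](/C=C\CCCC(=O)OC)O
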